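The easy step is to lay the two earlier runs side by side: autumn and spring carry the same charges of starting complex and leaving ligand and differ in incoming ligand.

common to all: starting complex 39 mM
- autumn: incoming ligand 0.67 equiv; leaving ligand 1 equiv; run made earlier
- spring: incoming ligand 1.5 equiv; leaving ligand 1 equiv; run made earlier
- flask: incoming ligand 1.00 equiv; leaving ligand 1.00 equiv; time 8.0 d

| autumn: time / d | autumn: complex with two exchanged / % | spring: time / d | spring: complex with two exchanged / % |
|---|---|---|---|
| 0.500 | 2 | 0.417 | 10 |
| 0.833 | 7 | 1.25 | 17 |
| 1.25 | 6 | 2.50 | 13 |
| 2.50 | 4 | 4.00 | 13 |
| 4.00 | 0 | 5.00 | 15 |
| 6.00 | 2 | 6.00 | 13 |

(scatter of a reading: 1.5 percentage points)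

* equivalents of incoming ligand to starting complex, everything else as given, that leave most complex with two exchanged at 8.0 d
* the amount of complex with two exchanged then, in percent of the starting complex charged
* the amount of complex with two exchanged with the amounts as given

- the numbers in the tables scatter with a standard deviation of 1.5 percentage points
- steps under discussion: complex with two exchanged + incoming ligand -> leaving ligand + complex with three exchanged; complex with two exchanged <-> isomer of the product; complex with one exchanged + incoming ligand -> leaving ligand + complex with two exchanged; starting complex + incoming ligand -> leaving ligand + complex with one exchanged

Under discussion are two exchanges in a row, a third exchange, and a reversible change of the complex with two exchanged into its isomer. In the first instants the complex with two exchanged is two uptakes of incoming ligand away from the starting complex: the autumn run shows 2% at 0.500 d, the spring run 10% at 0.417 d. In the middle it passes a peak, read as 7% at 0.833 d in autumn and 17% at 1.25 d in spring, and then falls. The fall appears in the ligand-poor autumn run too, which points to the isomer, the step that takes up no ligand. From 2.50 d on, the readings lie flat within their scatter of 1.5 percentage points, with means of 2.00% in autumn and 13.5% in spring. So the flask at 8.0 d should stand on such a plateau, and its height becomes a question of loading.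

In logarithms, the plateaus differ by 1.91 and the charges by 0.806, so the line through both runs has the slope 2.37. This is the loading exponent, the change in the logarithm of the plateau per change in the logarithm of the equivalents of incoming ligand. With autumn readings this low, it stays a loose reading. The flask holds 1.49 times the autumn charge, so the line puts it at 5.17%; a rising line has no maximum and offers no figure for the best loading.

The forecast, with the best loading “limited by over-exchange and slow tail conversion”, names 2.2 equiv giving 20%, and 5.5% for the flask, a little more than the line's figure.

The flask gives 6.06%, against 5.17% from the line, and the best loading is 2.28 equiv, giving 22.2%.

    complex with two exchanged + incoming ligand → leaving ligand + complex with three exchanged (k = 0.00140 L mol⁻¹ min⁻¹)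
    complex with two exchanged ⇌ isomer of the product (K = 3.10, k = 7.20 × 10⁻⁴ min⁻¹)
    complex with one exchanged + incoming ligand → leaving ligand + complex with two exchanged (k = 0.0180 L mol⁻¹ min⁻¹)
    starting complex + incoming ligand → leaving ligand + complex with one exchanged (k = 0.0350 L mol⁻¹ min⁻¹)

The largest single effect on the flask's 6.06% is the reversible change of the complex with two exchanged into its isomer: the same flask without that step reaches 24.5%. Without the shortage of incoming ligand, its limiting reagent with 0.016% of its charge left at 8.00 d, the flask reaches 19.9%. The loading exponent of 2.37, taken from the flask's 6.06% down to 0.600 equiv, gives 1.81%, and that neighbouring flask stands at 2.22%.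

(The data come from a simulation with made-up constants, and the scatter is random.)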